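A direct plan would brominate guaiacol A1 exhaustively to tetrabromoguaiacol A2, diazotise 2-amino-4,6-dibromophenol A3 to the isolated ortho-quinone diazide A4, and join A2 and A4 by a Rh2(OAc)4-catalysed carbene O–H insertion that would form the diaryl ether bond at ring B. Its weakest steps would be:
- the carbene insertion, because a quinoid carbene would have to be trapped by a hindered, weakly nucleophilic phenol in competition with Wolff-type ring contraction, azine formation and attack on bromine lone pairs;
- the isolation of the dry diazo oxide, which would add a light- and shock-sensitive solid but no complexity;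
- the fourth bromination of guaiacol, which would stall at the carbon meta to the hydroxyl or, if forced with FeBr3, would cost the methyl ether.

The route rests on making ring B (the dibromophenol ring) not as an arene but as a cyclohexanone: the ether oxygen of ring A is joined to an sp3 carbon by SN2 on an α-chloro ketone, and ring B is then aromatised with bromine. The key step exploits the pattern of ring B, where the hydroxyl at C2 has the ether oxygen (C1) and a bromine (C3) on its ortho carbons and a bromine (C5) para: these are the carbonyl, both α-carbons and the γ-carbon of a 2-aryloxycyclohexanone. One operation creates the arene, frees the phenol without a protecting group and places both bromines; no carbene, diazo compound or exhaustive bromination of an anisole is needed.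

Key step: step 3

Assumption: both starting materials are taken as commercial; the chloro ketone is used as the racemate, and the stereocentre it brings is erased in the last step (the target is achiral).

Step 1
Reactants: 1 3,4,5,6-tetrabromobenzene-1,2-diol (tetrabromocatechol)
Product: 2 3,4,5,6-tetrabromo-2-methoxyphenol
Conditions: MeI (1.0 equiv), KHCO3 (1.0 equiv), DMF, 40 °C, 16 h; aq HCl work-up, chromatography (recovered 1 recycled)
Reagents that add atoms: iodomethane, CI
Why: Williamson O-methylation of the intramolecularly hydrogen-bonded monoanion of a symmetric catechol: one equivalent of weak base should keep the second oxygen protonated, both hydroxyls are equivalent so no regiochemical question arises, and no stereocentre is formed.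

Step 2
Reactants: 2 3,4,5,6-tetrabromo-2-methoxyphenol; 3 2-chlorocyclohexan-1-one (racemic)
Product: 4 2-(2,3,4,5-tetrabromo-6-methoxyphenoxy)cyclohexan-1-one (racemic)
Conditions: K2CO3 (1.5 equiv), 3 (1.3 equiv), DMF, 60 °C, 12 h
Reagents that add atoms: none
Why: Williamson ether synthesis (SN2) on an α-halo ketone: the phenol (pKa about 6) is fully ionised by carbonate, its ring has no free carbon so only O-alkylation is possible, and the carbonyl-activated secondary chloride should accept even this hindered phenoxide while the weak base avoids Favorskii rearrangement; the new stereocentre at C2 is formed as the racemate and is erased in step 3.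

Step 3
Reactants: 4 2-(2,3,4,5-tetrabromo-6-methoxyphenoxy)cyclohexan-1-one
Product: 7 2,4-dibromo-6-(2,3,4,5-tetrabromo-6-methoxyphenoxy)phenol, via tribromo ketone 5 (not isolated), via bromophenol 6 (not isolated)
Conditions: Br2 (3.05 equiv), HBr (33% in AcOH, 2 mol %), dry ClCH2CH2Cl, 0 → 25 °C, 3 h; then 80 °C, N2 sweep, 4 h; then 0 °C, Br2 (1.0 equiv), 1 h; aq NaHSO3 work-up
Reagents that add atoms: bromine, BrBr
Why: Halogenative aromatisation of a cyclohexanone: HBr-catalysed enolisation and bromination should replace the three α-hydrogens of 4 (C2–H and C6–H2) to give 5, which on warming loses two molecules of HBr, at C2/C3 through the aryloxy-stabilised cation and at C6/C5 through the dienol, so that ring B aromatises to 6 with the former carbonyl as the free hydroxyl, the ether oxygen ortho to it and one bromine already on the other ortho carbon. The last equivalent of Br2 then enters para to the hydroxyl by SEAr and gives 7. The closest known reaction type is the conversion of polybrominated cyclohexanones into ortho- and para-bromophenols by dehydrobromination, here applied to a 2-aryloxy ketone. No ring is closed and no stereocentre is formed: ring B is carried in from 3 and the racemic centre at C2 is erased. The step needs bromine only on the carbons ortho and para to the new hydroxyl and an intact C2–O bond; the first is secured because the first portion of Br2 is consumed at the α-carbons before any C=C bond exists and because the hydroxyl outweighs the electron-poor aryloxy group in the final SEAr, the second by the dry, non-nucleophilic solvent, in which the C2 bromide can only lose HBr. Ring A has no free position, and sweeping out HBr spares its methyl ether.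

Compound list
1 | 3,4,5,6-tetrabromobenzene-1,2-diol (tetrabromocatechol) | Oc1c(O)c(Br)c(Br)c(Br)c1Br | starting material
2 | 3,4,5,6-tetrabromo-2-methoxyphenol | COc1c(O)c(Br)c(Br)c(Br)c1Br | intermediate
3 | 2-chlorocyclohexan-1-one (racemic) | O=C1CCCCC1Cl | starting material
4 | 2-(2,3,4,5-tetrabromo-6-methoxyphenoxy)cyclohexan-1-one (racemic) | COc1c(Br)c(Br)c(Br)c(Br)c1OC1CCCCC1=O | intermediate
5 | 2,6,6-tribromo-2-(2,3,4,5-tetrabromo-6-methoxyphenoxy)cyclohexan-1-one (racemic) | COc1c(Br)c(Br)c(Br)c(Br)c1OC1(Br)CCCC(Br)(Br)C1=O | intermediate
6 | 2-bromo-6-(2,3,4,5-tetrabromo-6-methoxyphenoxy)phenol | COc1c(Br)c(Br)c(Br)c(Br)c1Oc1cccc(Br)c1O | intermediate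
7 | 2,4-dibromo-6-(2,3,4,5-tetrabromo-6-methoxyphenoxy)phenol | COc1c(Br)c(Br)c(Br)c(Br)c1Oc1cc(Br)cc(Br)c1O | target

Total step count: 3. Longest linear sequence: 3 steps.

Steps most likely to fail

Step 3. The brominated C2 could ionise with loss of the aryloxy group. Bromine could also enter ring B ortho to the ether oxygen by addition to an enone formed while free Br2 is still present, and the dehydrobromination could stop short of the arene. The fallback gives up the aromatisation and sets out from 2. SNAr on commercial 2,4-dibromo-6-fluorobenzaldehyde F1 (K2CO3, DMAc, 120 °C) would give 2,4-dibromo-6-(2,3,4,5-tetrabromo-6-methoxyphenoxy)benzaldehyde F2. Baeyer–Villiger (Dakin-type) oxidation with mCPBA in CH2Cl2 would give 2,4-dibromo-6-(2,3,4,5-tetrabromo-6-methoxyphenoxy)phenyl formate F3, and methanolysis (K2CO3, MeOH) would return to the route at 7.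

Step 1. The second hydroxyl could be methylated before the first equivalent is consumed, leaving a mixture of diol, monoether and diether. The fallback sets out from 1. Exhaustive methylation (Me2SO4, K2CO3, acetone, reflux) would give 1,2,3,4-tetrabromo-5,6-dimethoxybenzene F4. Nucleophilic mono-demethylation (LiCl, DMF, 130 °C) would follow, in which the phenoxide formed by the first cleavage should prevent the second; acidification would return to the route at 2.

Step 2. Substitution by the hindered, weakly nucleophilic phenoxide could be slower than the base-induced self-condensation and dehydrochlorination of the chloro ketone. The fallback sets out from 2. Base-catalysed ring opening of cyclohexene oxide F5 (Cs2CO3 20 mol %, DMF, 110 °C) would give (±)-trans-2-(2,3,4,5-tetrabromo-6-methoxyphenoxy)cyclohexan-1-ol F6, and Dess–Martin oxidation (CH2Cl2, 25 °C) would return to the route at 4.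

Further compounds
F1 | step 3 | 2,4-dibromo-6-fluorobenzaldehyde | O=Cc1c(F)cc(Br)cc1Br
F2 | step 3 | 2,4-dibromo-6-(2,3,4,5-tetrabromo-6-methoxyphenoxy)benzaldehyde | COc1c(Br)c(Br)c(Br)c(Br)c1Oc1cc(Br)cc(Br)c1C=O
F3 | step 3 | 2,4-dibromo-6-(2,3,4,5-tetrabromo-6-methoxyphenoxy)phenyl formate | COc1c(Br)c(Br)c(Br)c(Br)c1Oc1cc(Br)cc(Br)c1OC=O
F4 | step 1 | 1,2,3,4-tetrabromo-5,6-dimethoxybenzene | COc1c(OC)c(Br)c(Br)c(Br)c1Br
F5 | step 2 | cyclohexene oxide (7-oxabicyclo[4.1.0]heptane, meso) | C1CCC2OC2C1
F6 | step 2 | (±)-trans-2-(2,3,4,5-tetrabromo-6-methoxyphenoxy)cyclohexan-1-ol (racemic, one enantiomer drawn) | COc1c(Br)c(Br)c(Br)c(Br)c1O[C@@H]1CCCC[C@H]1O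
A1 | direct plan | guaiacol (2-methoxyphenol) | COc1ccccc1O
A2 | direct plan | 3,4,5,6-tetrabromo-2-methoxyphenol | COc1c(O)c(Br)c(Br)c(Br)c1Br
A3 | direct plan | 2-amino-4,6-dibromophenol | Nc1cc(Br)cc(Br)c1O
A4 | direct plan | 2,4-dibromo-6-diazocyclohexa-2,4-dien-1-one | O=C1C(Br)=CC(Br)=CC1=[N+]=[N-]
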